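**Plan**

- Retrosynthesis first removes five MOM ethers, then opens the pyranone ring C (O1, C2, C3, C4, C4a, C8a) at its α-ketol unit C3(OH)–C4(=O), which lies next to the benzylic O1–C2 carbon. A retro-acyloin 1,2-shift of C2 leads back to a ring one atom smaller, the furan ring of a 3-hydroxy-2,3-dihydrobenzofuran-3-carbaldehyde.
- Further cuts: O1–C2 (phenoxide opening of an epoxide), the epoxide oxygen (Sharpless), ring A–vinyl (Suzuki), ring A–CH2 of the lavandulyl group (Negishi), ring A–CH2 of the hydroxyalkyl chain (directed metalation), and C2–C3 of lavandulol (Evans alkylation).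
- Forward: phloroglucinol (ring A) is desymmetrised as two MOM ethers and one TIPS ether, alkylated para to the future O1, then iodinated and brominated at the two remaining positions. The lavandulyl chain and then the ring-B propenol are coupled on.
- The furan ring closes in step 17 and is expanded to the pyranone ring in step 19; deprotection ends the route.
- Stereochemistry: the side-chain centre comes from an (R)-4-benzyloxazolidinone auxiliary. C2 comes from a D-(−)-DIPT Sharpless epoxidation of a (Z)-allylic alcohol followed by inversion in the phenoxide opening. C3 comes from the chelate-controlled suprafacial shift of the key step.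

Key step: step 19

Remark: the side-chain centre of the target is S, which is the spatial arrangement of (R)-lavandulol, because the CIP order changes when CH2OH becomes CH2Ar. Abbreviations: MOM = CH2OCH3, TIPS = Si(i-Pr)3, lavandulyl = 5-methyl-2-(prop-1-en-2-yl)hex-4-en-1-yl.

**Route**

Step 1
Reactants: 1 phloroglucinol
Product: 2 3,5-bis(methoxymethoxy)phenol
Conditions: MOMCl (2.0 equiv), i-Pr2NEt (2.5 equiv), DMF, 0 °C → rt
Reagents that add atoms: chloromethyl methyl ether, COCCl
Why: Base-mediated O-alkylation (MOM protection) of a C3-symmetric triol is statistical, so the bis-ether should be separable from the mono- and tris-ethers, which can be recycled, and it leaves free the one oxygen that becomes O1.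

Step 2
Reactants: 2 3,5-bis(methoxymethoxy)phenol
Product: 3 [3,5-bis(methoxymethoxy)phenoxy]triisopropylsilane
Conditions: TIPSCl (1.2 equiv), imidazole (2 equiv), DMF, rt
Reagents that add atoms: chlorotriisopropylsilane, CC(C)[Si](Cl)(C(C)C)C(C)C
Why: Silylation of the remaining phenol; the bulky, weakly coordinating OTIPS group should steer the next metalation away from its own ortho positions.

Step 3
Reactants: 4 4-bromo-2-methylbutan-2-ol
Product: 5 4-bromo-2-(methoxymethoxy)-2-methylbutane
Conditions: MOMCl (3 equiv), i-Pr2NEt (4 equiv), CH2Cl2, 40 °C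
Reagents that add atoms: chloromethyl methyl ether, COCCl
Why: Acetal-type O-alkylation (MOM protection) of the tertiary alcohol by the oxocarbenium-like electrophile, which the hindered amine base should allow without touching the primary bromide.

Step 4
Reactants: 3 [3,5-bis(methoxymethoxy)phenoxy]triisopropylsilane; 5 4-bromo-2-(methoxymethoxy)-2-methylbutane
Product: 7 {4-[3-(methoxymethoxy)-3-methylbutyl]-3,5-bis(methoxymethoxy)phenoxy}triisopropylsilane, via aryllithium 6 (not isolated)
Conditions: n-BuLi (1.1 equiv), THF, 0 °C, 1 h; then 5 (1.3 equiv), DMPU, 0 °C → rt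
Reagents that add atoms: none
Why: Directed ortho-metalation at the position flanked by two OMOM groups, followed by SN2 alkylation of the 2,6-dialkoxyaryllithium with a primary bromide, should place the chain para to the silyloxy group.

Step 5
Reactants: 7 chain-bearing arene
Product: 8 2-iodo derivative of 7
Conditions: NIS (1.05 equiv), MeCN, 0 °C, dark
Reagents that add atoms: N-iodosuccinimide, O=C1CCC(=O)N1I
Why: Electrophilic aromatic iodination of the highly activated arene at one of its two equivalent free positions; the first halogen lowers the reactivity enough for mono-substitution with one equivalent.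

Step 6
Reactants: 8 aryl iodide
Product: 9 2-bromo-6-iodo arene
Conditions: NBS (1.05 equiv), MeCN, −20 → 0 °C
Reagents that add atoms: N-bromosuccinimide, O=C1CCC(=O)N1Br
Why: Electrophilic aromatic bromination at the last free ring position, which should be faster than ipso attack at the iodinated carbon, gives a ring with two halogens of different reactivity.

Step 7
Reactants: 10 (4R)-4-benzyl-1,3-oxazolidin-2-one; 11 3-methylbut-2-enoyl chloride
Product: 13 (4R)-4-benzyl-3-(3-methylbut-2-enoyl)-1,3-oxazolidin-2-one, via lithium oxazolidinide 12 (not isolated)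
Conditions: n-BuLi (1.0 equiv), THF, −78 °C; then 11, −78 → 0 °C
Reagents that add atoms: none
Why: N-Acylation of the lithiated oxazolidinone with the acid chloride, the standard preparation of Evans imides.

Step 8
Reactants: 13 N-enoyl imide; 14 1-bromo-3-methylbut-2-ene (prenyl bromide)
Product: 16 (4R)-4-benzyl-3-[(2R)-5-methyl-2-(prop-1-en-2-yl)hex-4-enoyl]-1,3-oxazolidin-2-one, via sodium dienolate 15 (not isolated)
Conditions: NaHMDS (1.1 equiv), THF, −78 °C; then 14 (3 equiv), −78 → −45 °C
Reagents that add atoms: none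
Why: Evans deconjugative α-alkylation: the chelated sodium (Z)-dienolate should be alkylated at the α-carbon on the face opposite the benzyl group, which sets the 2R centre and moves the double bond into the isopropenyl position.

Step 9
Reactants: 16 alkylated imide
Product: 17 (R)-lavandulol
Conditions: LiBH4 (1.5 equiv), H2O (1.5 equiv), Et2O, 0 °C
Reagents that add atoms: none
Why: Reductive cleavage of the imide with LiBH4 at the exocyclic carbonyl should release the primary alcohol without base-induced epimerisation or conjugation of the β,γ-double bond.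

Step 10
Reactants: 17 (R)-lavandulol
Product: 18 (R)-lavandulyl iodide
Conditions: I2, PPh3, imidazole, CH2Cl2, 0 °C → rt
Reagents that add atoms: iodine, II
Why: Appel-type iodination of the primary alcohol by SN2 at CH2; the stereocentre is not involved.

Step 11
Reactants: 9 2-bromo-6-iodo arene; 18 (R)-lavandulyl iodide
Product: 20 lavandulyl aryl bromide, via alkylzinc iodide 19 (not isolated)
Conditions: 18, Zn dust, LiCl, THF, 35 °C; then 9, Pd(OAc)2 (3 mol%), SPhos (6 mol%), THF, 25 °C
Reagents that add atoms: none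
Why: Zinc insertion into the primary iodide and Negishi sp3–sp2 coupling, which should take place at the C–I bond and leave the C–Br bond because oxidative addition to the aryl iodide is much faster at room temperature; the stereocentre is β to zinc and is not touched.

Step 12
Reactants: 21 4-bromobenzene-1,3-diol
Product: 22 1-bromo-2,4-bis(methoxymethoxy)benzene
Conditions: MOMCl (2.5 equiv), i-Pr2NEt (3 equiv), CH2Cl2, 0 °C → rt
Reagents that add atoms: chloromethyl methyl ether, COCCl
Why: MOM protection of both phenols by O-alkylation.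

Step 13
Reactants: 22 1-bromo-2,4-bis(methoxymethoxy)benzene; 23 prop-2-yn-1-ol
Product: 24 3-[2,4-bis(methoxymethoxy)phenyl]prop-2-yn-1-ol
Conditions: Pd(PPh3)4 (3 mol%), CuI (5 mol%), i-Pr2NH, THF, 65 °C
Reagents that add atoms: none
Why: Sonogashira coupling of the aryl bromide with the terminal alkyne; the electron-rich bromide needs heating.

Step 14
Reactants: 24 aryl propargyl alcohol
Product: 25 (2Z)-3-[2,4-bis(methoxymethoxy)phenyl]-2-(pinacolatoboryl)prop-2-en-1-ol
Conditions: B2pin2 (1.1 equiv), CuCl (5 mol%), P(p-tol)3 (6 mol%), NaOt-Bu (15 mol%), MeOH (2 equiv), THF, rt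
Reagents that add atoms: bis(pinacolato)diboron, CC1(C)OB(OC1(C)C)B1OC(C)(C)C(C)(C)O1
Why: Copper-catalysed formal hydroboration (syn borylcupration, then protonation by methanol): copper should take the aryl-bearing carbon and boron C2, and the syn addition fixes the Z geometry with boron trans to the aryl group.

Step 15
Reactants: 20 lavandulyl aryl bromide; 25 (Z)-alkenyl boronate
Product: 26 (Z)-2,3-diarylallyl alcohol
Conditions: SPhos Pd G3 (5 mol%), K3PO4 (3 equiv), toluene/H2O 10:1, 80 °C
Reagents that add atoms: none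
Why: Suzuki–Miyaura coupling with retention of the alkene geometry; a bulky biarylphosphine ligand is chosen for the doubly ortho-substituted bromide.

Step 16
Reactants: 26 (Z)-2,3-diarylallyl alcohol
Product: 27 (2R,3S)-epoxy alcohol
Conditions: Ti(Oi-Pr)4 (20 mol%), D-(−)-DIPT (26 mol%), t-BuOOH (2 equiv, in decane), 4 Å MS, CH2Cl2, −25 °C
Reagents that add atoms: tert-butyl hydroperoxide, CC(C)(C)OO
Why: Sharpless asymmetric epoxidation, directed by the allylic hydroxyl group so that the two side-chain alkenes are not touched; with D-(−)-DIPT the oxygen should be delivered to the face that gives the 2R,3S epoxide.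

Step 17
Reactants: 27 (2R,3S)-epoxy alcohol
Product: 29 (2R,3R)-2-aryl-3-(hydroxymethyl)-2,3-dihydrobenzofuran-3-ol, via ammonium phenoxide 28 (not isolated)
Conditions: TBAF (1.2 equiv), THF, 0 °C → rt; aq. NH4Cl
Reagents that add atoms: none
Why: Fluoride cleaves the aryl silyl ether and the phenoxide opens the epoxide at the benzylic carbon (5-endo opening, as known for 2-hydroxystilbene oxides) by SN2 with inversion, which sets C2 as R and closes the furan ring.

Step 18
Reactants: 29 dihydrobenzofuran diol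
Product: 30 (2R,3S)-2-aryl-3-hydroxy-2,3-dihydrobenzofuran-3-carbaldehyde
Conditions: IBX (1.5 equiv), DMSO, 23 °C
Reagents that add atoms: none
Why: IBX oxidation of the primary alcohol; IBX does not cleave 1,2-diols and the tertiary alcohol cannot be oxidised.

Step 19
Reactants: 30 (2R,3S)-hydroxy aldehyde
Product: 31 penta-MOM (2R,3R)-flavanonol
Conditions: Al(Ot-Bu)3 (0.3 equiv), toluene, 0 → 40 °C; aq. Rochelle salt
Reagents that add atoms: none
Why: Proposed new method: the aluminium alkoxide of the tertiary carbinol binds the formyl oxygen in a five-membered chelate (C=O syn to C–O), and the ring bond C2–C3, which lies nearly perpendicular to the carbonyl plane, shifts suprafacially from C3 to the formyl carbon while C3 becomes the aryl ketone (α-ketol or acyloin rearrangement); alkoxide exchange with a new molecule of 30 should turn the catalyst over. The closest known reactions are the Lewis-acid-mediated ring-expanding acyloin rearrangements of 1-hydroxycycloalkanecarbaldehydes and the aluminium-alkoxide D-homoannulation of 17-hydroxy-20-keto steroids, but a 3-hydroxy-2,3-dihydrobenzofuran-3-carbaldehyde has not been used. The pyranone ring is not closed by a cyclisation; it arises from the furan ring by insertion of the formyl carbon between C2 and C3 (1,2-alkyl shift, five to six). C2 migrates with retention and keeps the R configuration set in step 17, and the new carbinol centre C3 is fixed by the chelate geometry: the migrating carbon enters the formyl face on which it already lies, which, with the aryl group cis to the formyl group, should give the 2,3-trans (2R,3R) isomer that is also the more stable one. The step needs migration of C2 in preference to the ring-A carbon C3a and no ionisation of the benzylic C2–O1 bond: C2 is a benzylic, oxygen-bearing carbon and its shift creates a ketone conjugated with the trioxygenated ring A, a shift of C3a would give the 4-hydroxy-3-ketone that is the acyloin isomer of 31 and should be funnelled to it by a 1,2-hydride shift in the same chelate, and the neutral, weakly Lewis acidic alkoxide should leave the MOM ethers and the C2–O1 bond alone.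

Step 20
Reactants: 31 penta-MOM flavanonol
Product: 32 target
Conditions: ZnBr2 (5 equiv), n-PrSH (10 equiv), CH2Cl2, 0 °C, 15 min
Reagents that add atoms: none
Why: Lewis-acid/thiol cleavage of MOM ethers (ZnBr2 activates the acetal, the thiol traps the methoxymethyl cation) should remove the four aryl ethers and the tertiary alkyl ether quickly at 0 °C without protic acid, which protects the alkenes, the tertiary alcohol and the C2 centre.

**Compound list**

1 | benzene-1,3,5-triol (phloroglucinol) | Oc1cc(O)cc(O)c1 | starting material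
2 | 3,5-bis(methoxymethoxy)phenol | COCOc1cc(O)cc(OCOC)c1 | intermediate
3 | [3,5-bis(methoxymethoxy)phenoxy]tri(propan-2-yl)silane | COCOc1cc(OCOC)cc(O[Si](C(C)C)(C(C)C)C(C)C)c1 | intermediate
4 | 4-bromo-2-methylbutan-2-ol | CC(C)(O)CCBr | starting material
5 | 4-bromo-2-(methoxymethoxy)-2-methylbutane | COCOC(C)(C)CCBr | intermediate
6 | [2,6-bis(methoxymethoxy)-4-(triisopropylsilyloxy)phenyl]lithium | COCOc1cc(O[Si](C(C)C)(C(C)C)C(C)C)cc(OCOC)c1[Li] | intermediate (not isolated)
7 | {4-[3-(methoxymethoxy)-3-methylbutyl]-3,5-bis(methoxymethoxy)phenoxy}tri(propan-2-yl)silane | COCOC(C)(C)CCc1c(OCOC)cc(O[Si](C(C)C)(C(C)C)C(C)C)cc1OCOC | intermediate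
8 | {2-iodo-4-[3-(methoxymethoxy)-3-methylbutyl]-3,5-bis(methoxymethoxy)phenoxy}tri(propan-2-yl)silane | COCOC(C)(C)CCc1c(OCOC)cc(O[Si](C(C)C)(C(C)C)C(C)C)c(I)c1OCOC | intermediate
9 | {2-bromo-6-iodo-4-[3-(methoxymethoxy)-3-methylbutyl]-3,5-bis(methoxymethoxy)phenoxy}tri(propan-2-yl)silane | COCOC(C)(C)CCc1c(OCOC)c(Br)c(O[Si](C(C)C)(C(C)C)C(C)C)c(I)c1OCOC | intermediate
10 | (4R)-4-benzyl-1,3-oxazolidin-2-one | O=C1N[C@H](Cc2ccccc2)CO1 | starting material
11 | 3-methylbut-2-enoyl chloride | CC(C)=CC(=O)Cl | starting material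
12 | N-lithio-(4R)-4-benzyl-1,3-oxazolidin-2-one | [Li]N1[C@H](Cc2ccccc2)COC1=O | intermediate (not isolated)
13 | (4R)-4-benzyl-3-(3-methylbut-2-enoyl)-1,3-oxazolidin-2-one | CC(C)=CC(=O)N1[C@H](Cc2ccccc2)COC1=O | intermediate
14 | 1-bromo-3-methylbut-2-ene | CC(C)=CCBr | starting material
15 | sodium (Z)-dienolate of 13 (O– cis to the isopropenyl group) | C=C(C)/C=C(\[O-])N1[C@H](Cc2ccccc2)COC1=O.[Na+] | intermediate (not isolated)
16 | (4R)-4-benzyl-3-[(2R)-5-methyl-2-(prop-1-en-2-yl)hex-4-enoyl]-1,3-oxazolidin-2-one | C=C(C)[C@@H](CC=C(C)C)C(=O)N1[C@H](Cc2ccccc2)COC1=O | intermediate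
17 | (2R)-5-methyl-2-(prop-1-en-2-yl)hex-4-en-1-ol, (R)-lavandulol | CC(C)=CC[C@@H](CO)C(C)=C | intermediate
18 | (3R)-3-(iodomethyl)-2,6-dimethylhepta-1,5-diene, (R)-lavandulyl iodide | CC(C)=CC[C@@H](CI)C(C)=C | intermediate
19 | [(2R)-5-methyl-2-(prop-1-en-2-yl)hex-4-en-1-yl]zinc iodide | CC(C)=CC[C@@H](C[Zn]I)C(C)=C | intermediate (not isolated)
20 | {2-bromo-4-[3-(methoxymethoxy)-3-methylbutyl]-3,5-bis(methoxymethoxy)-6-[(2S)-5-methyl-2-(prop-1-en-2-yl)hex-4-en-1-yl]phenoxy}tri(propan-2-yl)silane | COCOC(C)(C)CCc1c(OCOC)c(Br)c(O[Si](C(C)C)(C(C)C)C(C)C)c(C[C@H](CC=C(C)C)C(C)=C)c1OCOC | intermediate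
21 | 4-bromobenzene-1,3-diol | Oc1ccc(Br)c(O)c1 | starting material
22 | 1-bromo-2,4-bis(methoxymethoxy)benzene | COCOc1ccc(Br)c(OCOC)c1 | intermediate
23 | prop-2-yn-1-ol | C#CCO | starting material
24 | 3-[2,4-bis(methoxymethoxy)phenyl]prop-2-yn-1-ol | COCOc1ccc(C#CCO)c(OCOC)c1 | intermediate
25 | (2Z)-3-[2,4-bis(methoxymethoxy)phenyl]-2-(4,4,5,5-tetramethyl-1,3,2-dioxaborolan-2-yl)prop-2-en-1-ol | OC/C(B1OC(C)(C)C(C)(C)O1)=C\c1ccc(OCOC)cc1OCOC | intermediate
26 | (2Z)-3-[2,4-bis(methoxymethoxy)phenyl]-2-{3-[3-(methoxymethoxy)-3-methylbutyl]-2,4-bis(methoxymethoxy)-5-[(2S)-5-methyl-2-(prop-1-en-2-yl)hex-4-en-1-yl]-6-(triisopropylsilyloxy)phenyl}prop-2-en-1-ol | COCOC(C)(C)CCc1c(OCOC)c(/C(CO)=C/c2ccc(OCOC)cc2OCOC)c(O[Si](C(C)C)(C(C)C)C(C)C)c(C[C@H](CC=C(C)C)C(C)=C)c1OCOC | intermediate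
27 | [(2R,3S)-3-[2,4-bis(methoxymethoxy)phenyl]-2-{3-[3-(methoxymethoxy)-3-methylbutyl]-2,4-bis(methoxymethoxy)-5-[(2S)-lavandulyl]-6-(triisopropylsilyloxy)phenyl}oxiran-2-yl]methanol | OC[C@@]1(c2c(OCOC)c(CCC(C)(C)OCOC)c(OCOC)c(C[C@H](CC=C(C)C)C(C)=C)c2O[Si](C(C)C)(C(C)C)C(C)C)O[C@H]1c1ccc(OCOC)cc1OCOC | intermediate
28 | tetrabutylammonium phenoxide of 27 (TIPS removed, epoxide intact) | OC[C@@]1(c2c(OCOC)c(CCC(C)(C)OCOC)c(OCOC)c(C[C@H](CC=C(C)C)C(C)=C)c2[O-])O[C@H]1c1ccc(OCOC)cc1OCOC.CCCC[N+](CCCC)(CCCC)CCCC | intermediate (not isolated)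
29 | (2R,3R)-2-[2,4-bis(methoxymethoxy)phenyl]-3-(hydroxymethyl)-5-[3-(methoxymethoxy)-3-methylbutyl]-4,6-bis(methoxymethoxy)-7-[(2S)-5-methyl-2-(prop-1-en-2-yl)hex-4-en-1-yl]-2,3-dihydro-1-benzofuran-3-ol | OC[C@@]1(O)[C@@H](c2ccc(OCOC)cc2OCOC)Oc2c(C[C@H](CC=C(C)C)C(C)=C)c(OCOC)c(CCC(C)(C)OCOC)c(OCOC)c12 | intermediate
30 | (2R,3S)-2-[2,4-bis(methoxymethoxy)phenyl]-3-hydroxy-5-[3-(methoxymethoxy)-3-methylbutyl]-4,6-bis(methoxymethoxy)-7-[(2S)-5-methyl-2-(prop-1-en-2-yl)hex-4-en-1-yl]-2,3-dihydro-1-benzofuran-3-carbaldehyde | O=C[C@@]1(O)[C@@H](c2ccc(OCOC)cc2OCOC)Oc2c(C[C@H](CC=C(C)C)C(C)=C)c(OCOC)c(CCC(C)(C)OCOC)c(OCOC)c12 | intermediate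
31 | (2R,3R)-2-[2,4-bis(methoxymethoxy)phenyl]-3-hydroxy-6-[3-(methoxymethoxy)-3-methylbutyl]-5,7-bis(methoxymethoxy)-8-[(2S)-5-methyl-2-(prop-1-en-2-yl)hex-4-en-1-yl]-2,3-dihydro-4H-chromen-4-one | C=C(C)[C@@H](CC=C(C)C)Cc1c(OCOC)c(CCC(C)(C)OCOC)c(OCOC)c2c1O[C@H](c1ccc(OCOC)cc1OCOC)[C@@H](O)C2=O | intermediate
32 | (2R,3R)-2-(2,4-dihydroxyphenyl)-3,5,7-trihydroxy-6-(3-hydroxy-3-methylbutyl)-8-[(2S)-5-methyl-2-(prop-1-en-2-yl)hex-4-en-1-yl]-2,3-dihydro-4H-chromen-4-one | C=C(C)[C@@H](CC=C(C)C)Cc1c(O)c(CCC(C)(C)O)c(O)c2c1O[C@H](c1ccc(O)cc1O)[C@@H](O)C2=O | target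

**Step count and risks**

Total: 20 steps. Longest linear sequence: 12 steps (1, 2, 4, 5, 6, 11, 15, 16, 17, 18, 19, 20) from phloroglucinol.

Step 19 (proposed new method). The 1,2-shift may be slower than decay of the hydroxy aldehyde (dimerisation, Tishchenko-type reaction at aluminium), or the Lewis acid may ionise the benzylic C2–O1 bond and erode the configuration at C2. The fallback gives up the ring expansion and uses the known chalcone epoxide route; it sets out from 20 and 22 and comes back at 31. Heck coupling of 22 with N-methoxy-N-methylacrylamide should give the cinnamoyl Weinreb amide F1. Bromine–lithium exchange on 20 (t-BuLi, −95 °C) should give the aryllithium F2, which adds to F1 to give the 2'-silyloxy chalcone F3. Juliá–Colonna epoxidation (poly-L-leucine, urea–H2O2, DBU) should give the (2R,3S)-epoxy ketone F4. TBAF then frees the phenoxide F5, which should open the epoxide at the benzylic carbon (6-endo, inversion) and give 31 directly.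

Step 16. Oxygen transfer to a crowded trisubstituted (Z)-allylic alcohol may be slow and poorly face-selective, more so if rotation about the aryl–vinyl bond is slow, and the titanium Lewis acid may open the electron-rich benzylic epoxide.

Step 15. Protodeboronation of 25 may outrun transmetalation to an aryl–palladium centre flanked by OTIPS and OMOM. The fallback removes the bulk before the coupling; it sets out from 20 and comes back at 26. TBAF should give the bromophenol F6. Suzuki–Miyaura coupling of F6 with 25, now next to a small hydroxyl group, should give the phenolic allyl alcohol F7. Deprotonation of the phenol alone (NaH, 1.0 equiv, −20 °C) and silylation with TIPSOTf should give 26.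

**Further compounds**

F1 | step 19 | (2E)-3-[2,4-bis(methoxymethoxy)phenyl]-N-methoxy-N-methylprop-2-enamide | CON(C)C(=O)/C=C/c1ccc(OCOC)cc1OCOC
F2 | step 19 | aryllithium from 20 (lithium in place of bromine) | [Li]c1c(OCOC)c(CCC(C)(C)OCOC)c(OCOC)c(C[C@H](CC=C(C)C)C(C)=C)c1O[Si](C(C)C)(C(C)C)C(C)C
F3 | step 19 | (2E)-3-[2,4-bis(methoxymethoxy)phenyl]-1-{3-[3-(methoxymethoxy)-3-methylbutyl]-2,4-bis(methoxymethoxy)-5-[(2S)-lavandulyl]-6-(triisopropylsilyloxy)phenyl}prop-2-en-1-one | O=C(/C=C/c1ccc(OCOC)cc1OCOC)c1c(OCOC)c(CCC(C)(C)OCOC)c(OCOC)c(C[C@H](CC=C(C)C)C(C)=C)c1O[Si](C(C)C)(C(C)C)C(C)C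
F4 | step 19 | [(2R,3S)-3-[2,4-bis(methoxymethoxy)phenyl]oxiran-2-yl]{3-[3-(methoxymethoxy)-3-methylbutyl]-2,4-bis(methoxymethoxy)-5-[(2S)-lavandulyl]-6-(triisopropylsilyloxy)phenyl}methanone | O=C([C@@H]1O[C@H]1c1ccc(OCOC)cc1OCOC)c1c(OCOC)c(CCC(C)(C)OCOC)c(OCOC)c(C[C@H](CC=C(C)C)C(C)=C)c1O[Si](C(C)C)(C(C)C)C(C)C
F5 | step 19 | tetrabutylammonium phenoxide of F4 (TIPS removed) | O=C([C@@H]1O[C@H]1c1ccc(OCOC)cc1OCOC)c1c(OCOC)c(CCC(C)(C)OCOC)c(OCOC)c(C[C@H](CC=C(C)C)C(C)=C)c1[O-].CCCC[N+](CCCC)(CCCC)CCCC
F6 | step 15 | 2-bromo-4-[3-(methoxymethoxy)-3-methylbutyl]-3,5-bis(methoxymethoxy)-6-[(2S)-5-methyl-2-(prop-1-en-2-yl)hex-4-en-1-yl]phenol | COCOC(C)(C)CCc1c(OCOC)c(Br)c(O)c(C[C@H](CC=C(C)C)C(C)=C)c1OCOC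
F7 | step 15 | 2-[(1Z)-1-[2,4-bis(methoxymethoxy)phenyl]-3-hydroxyprop-1-en-2-yl]-4-[3-(methoxymethoxy)-3-methylbutyl]-3,5-bis(methoxymethoxy)-6-[(2S)-5-methyl-2-(prop-1-en-2-yl)hex-4-en-1-yl]phenol | COCOC(C)(C)CCc1c(OCOC)c(/C(CO)=C/c2ccc(OCOC)cc2OCOC)c(O)c(C[C@H](CC=C(C)C)C(C)=C)c1OCOC
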